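The runs are simulated with constants of no real substance; the scatter is artificial.

Take a one-step world: substrate and partner go to product and back on the catalyst, so a run stands still once product over substrate over dissolved partner reaches a constant. Do these runs allow that reading?

| flask | substrate | gas | catalyst | remark | time |
|---|---|---|---|---|---|
| south | 0.65 M | 190 mM (held) | 0.14 mol% | run made earlier |  |
| north-west | 0.98 M | 190 mM (held) | 0.14 mol% | run made earlier |  |
| north-east | 1.3 M | 190 mM (held) | 0.21 mol% | run made earlier |  |
| flask | 1.3 M | 190 mM (held) | 0.14 mol% |  | 3.0 min |

| run | time / min | product / % | substrate / % |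
|---|---|---|---|
| south | 0.667 | 34.4 | 66.4 |
| south | 1.33 | 57.5 | 41.9 |
| south | 2.00 | 70.4 | 30.4 |
| south | 2.50 | 74.8 | 25.1 |
| south | 3.00 | 78.6 | 21.0 |
| south | 4.00 | 81.2 | 18.4 |
| north-west | 0.667 | 37.3 | 62.3 |
| north-west | 1.33 | 62.4 | 37.6 |
| north-west | 2.00 | 74.5 | 25.2 |
| north-west | 2.50 | 78.7 | 20.9 |
| north-west | 3.00 | 81.5 | 19.4 |
| north-west | 4.00 | 81.9 | 17.4 |
| north-east | 0.333 | 22.5 | 77.5 |
| north-east | 0.833 | 51.6 | 48.5 |
| north-east | 1.50 | 72.9 | 27.4 |
| north-east | 2.50 | 81.7 | 19.1 |
| north-east | 4.00 | 82.5 | 16.8 |

(readings scatter by 0.5 percentage points)

- at the start none of partner is dissolved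
- steps that have been proposed: gas <-> partner; substrate + partner + catalyst <-> product + catalyst

- grey: doubling the saturation concentration of gas, all else as stated
- teal: doubling the amount of catalyst, all else as stated
- amber: doubling the transfer coefficient of the gas, all else as stated

1. the product standing at 3.0 min, as a percentage of the substrate charged
2. the change that raises the amount of product at 3.0 min, in percent of the substrate charged most ("none" if none brings more than 2 percentage points) (grey / teal / amber / none)
3. amount of product at 3.0 min, in percent of the substrate charged, after teal

**Where does the flask stop?** Read the ceiling constant K, the equilibrium constant: product divided by substrate and by partner at the end of a run. Taking partner as saturated at 190 mM at the last north-east reading gives K = 25.8 M⁻¹, a reading with its scatter. With c the saturation concentration, the ceiling is Kc/(1+Kc), which is 83.1% of the substrate charged.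

**And at 3.0 min?** The flask differs from north-east in loading. If time scaled with catalyst, it would match north-east at 2.00 min, and between those readings stands about 77.3%.

**Does time scale so?** No. From south to north-west, catalyst concentration grows 1.51 times, but the first product reading grows 1.08 times.

**So go round again.** At this loading and time, south gave 78.6% and north-west 81.5%, rising with the charge, so 77.3% is too low. My figure is about 81.5%, which leaves 1.6 percentage points to the ceiling.

**Which change?** Teal and amber leave K and the saturation as they are, and that gap is less than 2 points. Grey lifts the ceiling to 90.8%. I choose grey, with teal just under the ceiling.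

The forecast says 81%, grey and 82.6% after teal, holding that “Teal and amber only speed the approach”. Its 81% stands a little below my figure.

The flask gives 81.4%. Grey adds 9.1 points, teal 1.1 points (to 82.4%) and amber 0.94 points.

    gas ⇌ partner, rate k1*(csat - [partner]) (kL = 0.130 s⁻¹)
    substrate + partner + catalyst ⇌ product + catalyst, rate k2*[substrate]*[partner]*[catalyst] forward; the back reaction follows from the equilibrium constant (K = 25.0 M⁻¹, k = 100 M⁻² s⁻¹)

The forecast's figure would fail in a run at 0.073 mol% catalyst, where the answer has moved by 5 points, or at 2.05 min. In the flask at 3.00 min, product 81.4%, substrate 18.6% and partner 0.185 M give a quotient of 23.6 M⁻¹, which is 94.4% of the 25 M⁻¹ in the equations. The neighbouring flask, read at 2.0 min, holds 75.8% product, 24.2% substrate and 0.167 M partner. The ceiling reckoning with the reading 25.8 M⁻¹ and that partner gives 81.2%, and this neighbour holds less product than that. Its quotient is 18.7 M⁻¹, which is 74.8% of the 25 M⁻¹ in the equations.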